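## Retrosynthetic overview

1. Feature: in the primed benzene ring (C4a'–C5'–C6'–C7'–C8'–C8a'), the ether oxygen on C6' and the ring oxygen O1' on C8a' are para. This is a hydroquinone pattern, and the C6' oxygen is also O8 of the tetrahydro unit.
2. Last disconnection: the primed pyranone ring goes back to an o-hydroxyacetophenone through O-acylation, acyl shift and cyclodehydration.
3. Key disconnection: the primed benzene ring is cut at C5'–C6', C4a'–C8a' and C8'–C8a'. The parts are a chromium carbene carrying O8 and a 1-methoxyvinyl group, a ketal-bearing terminal alkyne, and one CO ligand. The hindered C8–O–aryl ether is therefore never made by substitution.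
4. The 8-alcohol goes back to a silyl enol ether and an ynal (C4a–C4 aldol, oxidation, O1–C2 closure). Its carbocycle is the enantiopure cis-dihydrodiol of bromobenzene (C7, C8), with C6 set by an anti epoxidation and C5 by an SN2 opening.
5. Ring order: carbocycle (bought), unprimed pyranone, primed benzene ring, primed pyranone.

Key step: step 15

Remark: the SMILES is read as 5S,6R,7S,8S (5,6-trans, 6,7-trans, 7,8-cis); unprimed locants belong to the tetrahydro unit and are used for its carbocycle from the first compound on (C8a carries Br, C4a is the vinylic CH), primed locants belong to the aromatic chromone; PMB = 4-methoxybenzyl, TES = triethylsilyl, BDA = (2S,3S)-2,3-dimethoxybutane-2,3-diyl bridging O6 and O7; the bromodiol is taken as the purchasable product of whole-cell dioxygenase oxidation of bromobenzene.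

## Route

Step 1
Reactants: 1 (1S,2S)-3-bromocyclohexa-3,5-diene-1,2-diol
Product: 2 (3aS,7aS)-4-bromo-2,2-dimethyl-3a,7a-dihydro-1,3-benzodioxole (7,8-O-isopropylidene derivative of 1)
Conditions: Me2C(OMe)2, p-TsOH (cat.), CH2Cl2, 0 °C → rt
Reagents that add atoms: 2,2-dimethoxypropane, COC(C)(C)OC
Why: Acid-catalysed transketalisation on the cis-7,8-diol gives the cis-fused dioxolane, which stops dehydrative aromatisation, shields one face of the diene and touches no stereocentre.

Step 2
Reactants: 2 acetonide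
Product: 3 anti-5,6-epoxide of 2 (oxirane oxygen on the face opposite to O7 and O8; 5R,6R,7S,8S)
Conditions: mCPBA, CH2Cl2, 0 °C → rt
Reagents that add atoms: mCPBA, O=C(OO)c1cccc(Cl)c1
Why: Prilezhaev epoxidation picks the electron-richer, bromine-free C5=C6 double bond and attacks the face opposite to the dioxolane, which sets the C6–O bond trans to O7.

Step 3
Reactants: 3 epoxide
Product: 4 (5S,6R,7S,8S)-8a-bromo-5-O-PMB-7,8-O-isopropylidenecyclohex-4a(8a)-ene-5,6,7,8-tetrol (6-OH free)
Conditions: PMBOH (3 equiv), NaH (1.2 equiv), DMF, 0 → 60 °C; H2O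
Reagents that add atoms: 4-methoxybenzyl alcohol, OCc1ccc(OC)cc1
Why: Base-mediated SN2 opening of the vinyl epoxide occurs at the allylic and less shielded C5 with inversion, which sets C5 (5,6-trans) and brings in O5 already protected.

Step 4
Reactants: 4 PMB ether acetonide
Product: 6 (5S,6R,7R,8S)-8a-bromo-5-O-PMB-6,7-O-BDA-cyclohex-4a(8a)-ene-5,6,7,8-tetrol (8-OH free and pseudoaxial), via triol 5 (not isolated)
Conditions: butane-2,3-dione, HC(OMe)3, CSA (cat.), MeOH, reflux
Reagents that add atoms: butane-2,3-dione, CC(=O)C(C)=O; trimethyl orthoformate, COC(OC)OC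
Why: Under butane-2,3-diacetal conditions the acetonide is methanolysed and the dioxane diacetal, which needs a trans-diequatorial diol and places both methoxy groups axial (anomeric effect, hence S,S acetal carbons), can form only on O6/O7, so the cis-related 8-OH is freed without a selective protection and the ring is locked with C5–O, C7–O and C8–H out of alignment with the later π system.

Step 5
Reactants: 6 alcohol
Product: 7 8-O-TES ether of 6 (5S,6R,7S,8S)
Conditions: TESCl, imidazole, DMF, 0 °C → rt
Reagents that add atoms: chlorotriethylsilane, CC[Si](Cl)(CC)CC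
Why: Standard silylation masks the only free hydroxyl with a group that survives organolithium, cold Lewis acid and periodinane but is lost in dilute acid.

Step 6
Reactants: 7 vinyl bromide
Product: 9 8a-trimethylsilyloxy analogue of 7 (silyl enol ether C8a=C4a), via vinyllithium 8 (not isolated)
Conditions: t-BuLi (2.1 equiv), Et2O, −78 °C; (TMSO)2, −78 → 0 °C; pentane, cold water wash
Reagents that add atoms: bis(trimethylsilyl) peroxide, C[Si](C)(C)OO[Si](C)(C)C; tert-butyllithium, [Li]C(C)(C)C (Li only in intermediate 8)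
Why: Bromine–lithium exchange followed by electrophilic oxygenation of the vinyllithium with the silyl peroxide gives the silyl enol ether regiospecifically at C8a=C4a, so no ketone has to be enolised between the C8 and C5 alkoxy groups, and ring strain forbids β-elimination from the cyclic vinyllithium.

Step 7
Reactants: 10 4-phenylbut-1-yne
Product: 12 5-phenylpent-2-ynal, via lithium acetylide 11 (not isolated)
Conditions: n-BuLi, THF, −78 °C; DMF, −78 → 0 °C; poured into cold 1 M HCl
Reagents that add atoms: N,N-dimethylformamide, CN(C)C=O; n-butyllithium, [Li]CCCC (Li only in intermediate 11)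
Why: Formylation of a lithium acetylide with DMF, with an acidic reverse quench that keeps the liberated dimethylamine from adding to the ynal.

Step 8
Reactants: 9 silyl enol ether; 12 5-phenylpent-2-ynal
Product: 13 (5S,6R,7S,8S)-4a-(1-hydroxy-5-phenylpent-2-yn-1-yl)-5-O-PMB-6,7-O-BDA-8-O-TES-cyclohexan-8a-one (mixture at C4a and at the carbinol carbon)
Conditions: BF3·OEt2 (1.1 equiv), CH2Cl2, −78 °C; aq NaHCO3
Reagents that add atoms: none
Why: The Mukaiyama aldol addition forms C4a–C4 under non-basic conditions while the diacetal holds the C5–O bond pseudo-equatorial and badly aligned for β-elimination, and the two new stereocentres are erased in steps 9 and 10 and need no control.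

Step 9
Reactants: 13 aldol
Product: 14 4a-(5-phenylpent-2-ynoyl) ketone (drawn as its C8a enol)
Conditions: DMP (1.2 equiv), CH2Cl2, 0 °C → rt
Reagents that add atoms: none
Why: Dess–Martin oxidation of a β-hydroxy ketone gives the 1,3-diketone, which rests as the hydrogen-bonded enol and thereby removes the C4a stereocentre.

Step 10
Reactants: 14 alkynoyl ketone
Product: 17 (5S,6R,7R,8S)-8-hydroxy-5-(4-methoxybenzyloxy)-6,7-O-BDA-2-(2-phenylethyl)-5,6,7,8-tetrahydro-4H-chromen-4-one, via enaminone 15 (not isolated), via 8-O-TES pyranone 16 (not isolated)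
Conditions: Et2NH (1.5 equiv), EtOH, rt; then 1 M HCl, THF, rt
Reagents that add atoms: diethylamine, CCNCC (atoms only in intermediate 15)
Why: Conjugate addition of the amine to the ynone gives an enaminone, acid then drives 6-endo addition–elimination by the C8a enol oxygen (the amine route from ynones to 4-pyranones and chromones), and the same acid removes the TES group while PMB and diacetal stay in place.

Step 11
Reactants: 18 methyl vinyl ether; 19 chromium hexacarbonyl Cr(CO)6
Product: 22 tetramethylammonium pentacarbonyl[(1-methoxyvinyl)(oxido)carbene]chromate, via 1-methoxyvinyllithium 20 (not isolated), via lithium acylchromate 21 (not isolated)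
Conditions: t-BuLi, THF, −78 → 0 °C; Cr(CO)6, Et2O, −78 °C → rt; Me4NBr, degassed H2O, extraction into CH2Cl2
Reagents that add atoms: tetramethylammonium bromide, C[N+](C)(C)C.[Br-]; tert-butyllithium, [Li]C(C)(C)C (Li only in intermediates 20, 21)
Why: In the Fischer route the α-lithiated enol ether adds to a CO ligand of Cr(CO)6, and cation exchange gives the storable acylchromate salt that dissolves in CH2Cl2.

Step 12
Reactants: 22 acylchromate salt; 17 8-alcohol
Product: 24 pentacarbonyl[(1-methoxyvinyl)(cyclitol-8-yloxy)carbene]chromium (cyclitol = 17 bound through O8; 5S,6R,7S,8S), via acetoxycarbene complex 23 (not isolated)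
Conditions: 22 (1.8 equiv), AcBr (1.7 equiv), CH2Cl2, −40 °C; then 17, −40 → −10 °C
Reagents that add atoms: acetyl bromide, CC(=O)Br (atoms only in intermediate 23)
Why: O-Acylation of the acylchromate gives a strongly electrophilic acetoxycarbene that the alcohol attacks at the carbene carbon by addition–elimination (the acyloxycarbene alcoholysis used for menthyl and sugar alkoxycarbene complexes), so O8 becomes the carbene oxygen, C8–O is not broken and C8 keeps its configuration.

Step 13
Reactants: 25 4-(trimethylsilyl)but-3-yn-2-one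
Product: 26 2-methyl-2-[(trimethylsilyl)ethynyl]-1,3-dioxolane
Conditions: (TMSOCH2)2, TMSOTf (cat.), CH2Cl2, −78 → −20 °C
Reagents that add atoms: 1,2-bis(trimethylsiloxy)ethane, C[Si](C)(C)OCCO[Si](C)(C)C
Why: Noyori ketalisation with the bis-silylated glycol works at low temperature and without water, which avoids conjugate addition to the ynone.

Step 14
Reactants: 26 silylated alkynyl ketal
Product: 27 2-ethynyl-2-methyl-1,3-dioxolane
Conditions: K2CO3 (cat.), MeOH, 0 °C → rt
Reagents that add atoms: none
Why: Base-catalysed protiodesilylation of the alkynylsilane frees the terminal alkyne and leaves the ketal untouched.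

Step 15
Reactants: 24 carbene complex; 27 2-ethynyl-2-methyl-1,3-dioxolane
Product: 29 4-(cyclitol-8-yloxy)-5-methoxy-2-(2-methyl-1,3-dioxolan-2-yl)phenol (cyclitol as in 24; 5S,6R,7S,8S), via tricarbonylchromium arene complex 28 (not isolated)
Conditions: 27 (2.5 equiv), THF (0.05 M), 50 °C, Ar; then air, Et2O, rt, daylight
Reagents that add atoms: none
Why: Thermal loss of one CO opens a site for 27, which inserts into the Cr=C bond with its CH terminus bonding to the carbene carbon (C5'–C6'), and CO insertion at the new carbene carbon (C4a'–C8a') gives a chromium-bound dienylketene. A six-electron electrocyclic closure joins the ketene carbon to the vinyl CH2 (C8'–C8a') and so closes the six-membered carbocycle, and enolisation gives the phenol as its Cr(CO)3 complex 28, from which air removes the metal. The closest known reaction is the Dötz benzannulation of alkenyl(alkoxy)carbene chromium complexes with terminal alkynes, which is established for 1-alkoxyalkenyl complexes of the dihydropyranyl and glycal type and for complexes whose alkoxy group is menthyl or a sugar. No stereocentre is formed and the C8–O bond is never touched, so the 7,8-cis relationship of 17 passes unchanged into the aryl ether. The step needs regioselective insertion, which the terminal alkyne secures because its quaternary ketal carbon avoids the alkoxy-bearing carbene carbon and ends next to the new hydroxyl, and it needs phenol formation over five- and four-membered ring products, which chromium, an alkenyl rather than aryl carbene and a donor solvent favour. Strong oxidants such as (NH4)2Ce(NO3)6 are kept out of the work-up because they would turn the 4-alkoxyphenol into the quinone with loss of the ether.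

Step 16
Reactants: 29 ketal phenol
Product: 30 1-[5-(cyclitol-8-yloxy)-2-hydroxy-4-methoxyphenyl]ethanone
Conditions: 1 M HCl, THF, 0 °C → rt
Reagents that add atoms: water, O
Why: Acid hydrolysis of the aryl-substituted dioxolane runs through an oxocarbenium ion stabilised by the electron-rich ring and is far faster than cleavage of the doubly anomerically stabilised diacetal or of the PMB ether.

Step 17
Reactants: 30 o-hydroxyacetophenone; 31 3-phenylpropanoyl chloride
Product: 32 2-acetyl-4-(cyclitol-8-yloxy)-5-methoxyphenyl 3-phenylpropanoate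
Conditions: Et3N, DMAP (cat.), CH2Cl2, 0 °C → rt
Reagents that add atoms: none
Why: DMAP-catalysed O-acylation of the only free hydroxyl, with a base too weak to remove C8–H.

Step 18
Reactants: 32 aryl ester
Product: 33 1-[5-(cyclitol-8-yloxy)-2-hydroxy-4-methoxyphenyl]-5-phenylpentane-1,3-dione
Conditions: MgBr2·OEt2 (2.5 equiv), i-Pr2NEt (3 equiv), CH2Cl2, rt; cold 1 M HCl
Reagents that add atoms: none
Why: In the soft-enolisation variant of the Baker–Venkataraman rearrangement, magnesium chelation of the acetyl and ester carbonyls lets a tertiary amine form the methyl ketone enolate, which takes the acyl group from O1' through a six-membered transition state, while the vinylogously acidic C8–H, held pseudo-equatorial by the diacetal, is not removed and E1cB loss of O7 is avoided.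

Step 19
Reactants: 33 1,3-diketone
Product: 35 target (5S,6R,7S,8S)-5,6,7-trihydroxy-8-{[7-methoxy-4-oxo-2-(2-phenylethyl)-4H-chromen-6-yl]oxy}-2-(2-phenylethyl)-5,6,7,8-tetrahydro-4H-chromen-4-one, via protected bischromone 34 (not isolated)
Conditions: TFA/H2O 9:1, anisole (5 equiv), 0 °C → rt; evaporation from MeOH
Reagents that add atoms: none
Why: In aqueous TFA the o-hydroxyaryl 1,3-diketone cyclodehydrates to the chromone, the diacetal is hydrolysed and the PMB ether is cleaved through the 4-methoxybenzyl cation that anisole traps, whereas ionisation at C5 or C8 is disfavoured by the electron-poor pyranone and the neighbouring oxygens, so all four stereocentres persist and no basic fluoride is needed.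

## Compound list

1 | (1S,2S)-3-bromocyclohexa-3,5-diene-1,2-diol | O[C@@H]1C(Br)=CC=C[C@@H]1O | starting material
2 | (3aS,7aS)-4-bromo-2,2-dimethyl-3a,7a-dihydro-1,3-benzodioxole | CC1(C)O[C@@H]2C(Br)=CC=C[C@@H]2O1 | intermediate
3 | anti-5,6-epoxide of 2 (5R,6R,7S,8S) | CC1(C)O[C@@H]2C(Br)=C[C@H]3O[C@H]3[C@@H]2O1 | intermediate
4 | 8a-bromo-5-O-PMB-7,8-O-isopropylidene cyclohexenetetrol, 6-OH free (5S,6R,7S,8S) | CC1(C)O[C@@H]2C(Br)=C[C@H](OCc3ccc(OC)cc3)[C@@H](O)[C@@H]2O1 | intermediate
5 | 8a-bromo-5-O-PMB cyclohexene-6,7,8-triol | O[C@@H]1C(Br)=C[C@H](OCc2ccc(OC)cc2)[C@@H](O)[C@@H]1O | intermediate (not isolated)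
6 | 8a-bromo-5-O-PMB-6,7-O-BDA cyclohexenetetrol, 8-OH free (5S,6R,7R,8S) | O[C@@H]1C(Br)=C[C@H](OCc2ccc(OC)cc2)[C@H]2O[C@](C)(OC)[C@@](C)(OC)O[C@H]12 | intermediate
7 | 8-O-TES ether of 6 | CC[Si](CC)(CC)O[C@@H]1C(Br)=C[C@H](OCc2ccc(OC)cc2)[C@H]2O[C@](C)(OC)[C@@](C)(OC)O[C@H]12 | intermediate
8 | C8a vinyllithium from 7 | CC[Si](CC)(CC)O[C@@H]1C([Li])=C[C@H](OCc2ccc(OC)cc2)[C@H]2O[C@](C)(OC)[C@@](C)(OC)O[C@H]12 | intermediate (not isolated)
9 | C8a trimethylsilyl enol ether | CC[Si](CC)(CC)O[C@@H]1C(O[Si](C)(C)C)=C[C@H](OCc2ccc(OC)cc2)[C@H]2O[C@](C)(OC)[C@@](C)(OC)O[C@H]12 | intermediate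
10 | 4-phenylbut-1-yne | C#CCCc1ccccc1 | starting material
11 | lithium 4-phenylbut-1-yn-1-ide | [Li]C#CCCc1ccccc1 | intermediate (not isolated)
12 | 5-phenylpent-2-ynal | O=CC#CCCc1ccccc1 | intermediate
13 | aldol adduct (C4a and carbinol carbon unassigned) | CC[Si](CC)(CC)O[C@@H]1C(=O)C(C(O)C#CCCc2ccccc2)[C@H](OCc2ccc(OC)cc2)[C@H]2O[C@](C)(OC)[C@@](C)(OC)O[C@H]12 | intermediate
14 | 4a-(5-phenylpent-2-ynoyl) ketone, C8a enol form | CC[Si](CC)(CC)O[C@@H]1C(O)=C(C(=O)C#CCCc2ccccc2)[C@H](OCc2ccc(OC)cc2)[C@H]2O[C@](C)(OC)[C@@](C)(OC)O[C@H]12 | intermediate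
15 | β-diethylamino enone from 14 | CC[Si](CC)(CC)O[C@@H]1C(O)=C(C(=O)C=C(CCc2ccccc2)N(CC)CC)[C@H](OCc2ccc(OC)cc2)[C@H]2O[C@](C)(OC)[C@@](C)(OC)O[C@H]12 | intermediate (not isolated)
16 | 8-O-TES tetrahydrochromone | CC[Si](CC)(CC)O[C@@H]1c2oc(CCc3ccccc3)cc(=O)c2[C@H](OCc2ccc(OC)cc2)[C@H]2O[C@](C)(OC)[C@@](C)(OC)O[C@H]12 | intermediate (not isolated)
17 | (5S,6R,7R,8S)-8-hydroxy-5-O-PMB-6,7-O-BDA-2-(2-phenylethyl)tetrahydrochromone | O[C@@H]1c2oc(CCc3ccccc3)cc(=O)c2[C@H](OCc2ccc(OC)cc2)[C@H]2O[C@](C)(OC)[C@@](C)(OC)O[C@H]12 | intermediate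
18 | methyl vinyl ether | C=COC | starting material
19 | chromium hexacarbonyl Cr(CO)6 | O=C=[Cr](=C=O)(=C=O)(=C=O)(=C=O)=C=O | starting material
20 | 1-methoxyvinyllithium | C=C([Li])OC | intermediate (not isolated)
21 | lithium pentacarbonyl[(1-methoxyvinyl)(oxido)carbene]chromate | [Li+].C=C(OC)C([O-])=[Cr](=C=O)(=C=O)(=C=O)(=C=O)=C=O | intermediate (not isolated)
22 | tetramethylammonium pentacarbonyl[(1-methoxyvinyl)(oxido)carbene]chromate | C=C(OC)C([O-])=[Cr](=C=O)(=C=O)(=C=O)(=C=O)=C=O.C[N+](C)(C)C | intermediate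
23 | pentacarbonyl[acetoxy(1-methoxyvinyl)carbene]chromium | C=C(OC)C(OC(C)=O)=[Cr](=C=O)(=C=O)(=C=O)(=C=O)=C=O | intermediate (not isolated)
24 | pentacarbonyl[(cyclitol-8-yloxy)(1-methoxyvinyl)carbene]chromium | C=C(OC)C(=[Cr](=C=O)(=C=O)(=C=O)(=C=O)=C=O)O[C@@H]1c2oc(CCc3ccccc3)cc(=O)c2[C@H](OCc2ccc(OC)cc2)[C@H]2O[C@](C)(OC)[C@@](C)(OC)O[C@H]12 | intermediate (key-step precursor)
25 | 4-(trimethylsilyl)but-3-yn-2-one | CC(=O)C#C[Si](C)(C)C | starting material
26 | 2-methyl-2-[(trimethylsilyl)ethynyl]-1,3-dioxolane | CC1(C#C[Si](C)(C)C)OCCO1 | intermediate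
27 | 2-ethynyl-2-methyl-1,3-dioxolane | C#CC1(C)OCCO1 | intermediate (key-step precursor)
28 | Cr(CO)3 complex of 29 (hexahapto bond to the new ring not drawn) | COc1cc(O)c(C2(C)OCCO2)cc1O[C@@H]1c2oc(CCc3ccccc3)cc(=O)c2[C@H](OCc2ccc(OC)cc2)[C@H]2O[C@](C)(OC)[C@@](C)(OC)O[C@H]12.O=C=[Cr](=C=O)=C=O | intermediate (not isolated)
29 | 4-(cyclitol-8-yloxy)-5-methoxy-2-(2-methyl-1,3-dioxolan-2-yl)phenol | COc1cc(O)c(C2(C)OCCO2)cc1O[C@@H]1c2oc(CCc3ccccc3)cc(=O)c2[C@H](OCc2ccc(OC)cc2)[C@H]2O[C@](C)(OC)[C@@](C)(OC)O[C@H]12 | intermediate (key-step product)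
30 | 1-[5-(cyclitol-8-yloxy)-2-hydroxy-4-methoxyphenyl]ethanone | COc1cc(O)c(C(C)=O)cc1O[C@@H]1c2oc(CCc3ccccc3)cc(=O)c2[C@H](OCc2ccc(OC)cc2)[C@H]2O[C@](C)(OC)[C@@](C)(OC)O[C@H]12 | intermediate
31 | 3-phenylpropanoyl chloride | O=C(Cl)CCc1ccccc1 | starting material
32 | 2-acetyl-4-(cyclitol-8-yloxy)-5-methoxyphenyl 3-phenylpropanoate | COc1cc(OC(=O)CCc2ccccc2)c(C(C)=O)cc1O[C@@H]1c2oc(CCc3ccccc3)cc(=O)c2[C@H](OCc2ccc(OC)cc2)[C@H]2O[C@](C)(OC)[C@@](C)(OC)O[C@H]12 | intermediate
33 | 1-[5-(cyclitol-8-yloxy)-2-hydroxy-4-methoxyphenyl]-5-phenylpentane-1,3-dione | COc1cc(O)c(C(=O)CC(=O)CCc2ccccc2)cc1O[C@@H]1c2oc(CCc3ccccc3)cc(=O)c2[C@H](OCc2ccc(OC)cc2)[C@H]2O[C@](C)(OC)[C@@](C)(OC)O[C@H]12 | intermediate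
34 | 5-O-PMB-6,7-O-BDA derivative of the target | COc1cc2oc(CCc3ccccc3)cc(=O)c2cc1O[C@@H]1c2oc(CCc3ccccc3)cc(=O)c2[C@H](OCc2ccc(OC)cc2)[C@H]2O[C@](C)(OC)[C@@](C)(OC)O[C@H]12 | intermediate (not isolated)
35 | CNP0125425.2 (5S,6R,7S,8S) | COc1cc2oc(CCc3ccccc3)cc(=O)c2cc1O[C@@H]1c2oc(CCc3ccccc3)cc(=O)c2[C@H](O)[C@@H](O)[C@@H]1O | target

## Step count and risks

Total step count: 19.
Longest linear sequence: 15 (steps 1–6, 8–10, 12, 15–19).

**Step 15.** Three processes threaten it.
- Insertion of the bulky alkyne may be slower than thermal decay of the hindered alkoxycarbene.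
- CO insertion may be bypassed, which leads to five- or four-membered rings.
- The electron-rich phenol may be over-oxidised during demetallation.

The fallback makes the ether by substitution with inversion; it sets out from 17 and comes back at 30. Alcohol 17 is oxidised with Dess–Martin periodinane to the 8-ketone F1. Luche reduction (NaBH4, CeCl3·7H2O, MeOH, −78 °C) with axial hydride delivery should give the pseudo-equatorial 8-epi alcohol F2. A Mitsunobu etherification (PPh3, DIAD, toluene, 0 °C) follows with purchased 1-(2,5-dihydroxy-4-methoxyphenyl)ethanone (COc1cc(O)c(C(C)=O)cc1O). Its chelated 2-OH stays inert, so the 5-OH reacts, C8 is inverted and 30 results.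

**Step 12.** Attack of the hindered pseudoaxial alcohol on the thermally labile acetoxycarbene may be slower than its decomposition. The alcohol may also add in conjugate fashion to the vinyl terminus.

The fallback forms the C8–O–aryl bond by copper-catalysed oxidative arylation; it sets out from 17 (with 31) and comes back at 32. Purchased 1-(5-bromo-2-hydroxy-4-methoxyphenyl)ethanone (COc1cc(O)c(C(C)=O)cc1Br) is acylated with 31 (Et3N, DMAP) to the bromoaryl ester F3. Miyaura borylation (B2pin2, PdCl2(dppf), KOAc, dioxane, 80 °C) gives the pinacol boronate F4, and KHF2 in aqueous MeOH gives the potassium trifluoroborate F5. Chan–Lam type coupling of F5 with 17 (Cu(OAc)2·H2O cat., DMAP, 4 Å sieves, O2, CH2Cl2, rt) then gives 32 without strong base.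

**Step 8.** The Lewis acid may trigger loss of the C5 alkoxy group from the silyl enol ether (vinylogous elimination). Protodesilylation may also outrun C–C bond formation.

The fallback builds the pyranone in one thermal cycloaddition without Lewis acid; it sets out from 9 and comes back at 17. Meldrum's acid is acylated with 31 (pyridine, CH2Cl2) to the acyl Meldrum's acid F6, which on heating with acetone in toluene gives the dioxinone F7. Thermolysis of F7 (toluene, 110 °C) in the presence of 9 releases the acylketene F8. Its [4+2] cycloaddition with the enol ether double bond gives the 8a-silyloxy dihydropyranone F9. Treatment with 1 M HCl in THF then eliminates silanol and removes the TES group to give 17.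

## Further compounds

F1 | step 15 | (5S,6R,7S)-8-oxo-5-O-PMB-6,7-O-BDA-2-(2-phenylethyl)tetrahydrochromone | O=C1c2oc(CCc3ccccc3)cc(=O)c2[C@H](OCc2ccc(OC)cc2)[C@H]2O[C@](C)(OC)[C@@](C)(OC)O[C@H]12
F2 | step 15 | (5S,6R,7R,8R)-8-epi alcohol | O[C@H]1c2oc(CCc3ccccc3)cc(=O)c2[C@H](OCc2ccc(OC)cc2)[C@H]2O[C@](C)(OC)[C@@](C)(OC)O[C@H]12
F3 | step 12 | 2-acetyl-4-bromo-5-methoxyphenyl 3-phenylpropanoate | COc1cc(OC(=O)CCc2ccccc2)c(C(C)=O)cc1Br
F4 | step 12 | 2-acetyl-5-methoxy-4-(4,4,5,5-tetramethyl-1,3,2-dioxaborolan-2-yl)phenyl 3-phenylpropanoate | COc1cc(OC(=O)CCc2ccccc2)c(C(C)=O)cc1B1OC(C)(C)C(C)(C)O1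
F5 | step 12 | potassium [5-acetyl-2-methoxy-4-(3-phenylpropanoyloxy)phenyl]trifluoroborate | COc1cc(OC(=O)CCc2ccccc2)c(C(C)=O)cc1[B-](F)(F)F.[K+]
F6 | step 8 | 5-(1-hydroxy-3-phenylpropylidene)-2,2-dimethyl-1,3-dioxane-4,6-dione | CC1(C)OC(=O)C(=C(O)CCc2ccccc2)C(=O)O1
F7 | step 8 | 2,2-dimethyl-6-(2-phenylethyl)-4H-1,3-dioxin-4-one | CC1(C)OC(CCc2ccccc2)=CC(=O)O1
F8 | step 8 | 3-oxo-5-phenylpent-1-en-1-one (acylketene) | O=C=CC(=O)CCc1ccccc1
F9 | step 8 | 8a-trimethylsilyloxy-4a,8a-dihydro cycloadduct (C4a, C8a unassigned) | CC[Si](CC)(CC)O[C@@H]1C2(O[Si](C)(C)C)OC(CCc3ccccc3)=CC(=O)C2[C@H](OCc2ccc(OC)cc2)[C@H]2O[C@](C)(OC)[C@@](C)(OC)O[C@H]12
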